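At 0.500 d the alder flask still held 86.7% of its Z, and at 3.00 d it held 61.8%. The new set-ups use the same charge.

| flask | Z | E | remark | time |
|---|---|---|---|---|
| alder | 2 M | 0.80 equiv | run made earlier |  |
| Tuesday's | 2.0 M | 0.800 equiv | everything together in a closed stirred flask, run for 3.0 d | 3.0 d |
| Wednesday's | 2.0 M | 0.800 equiv | a tube with plug flow, the mixed feed as stated, residence time 3.0 d | 3.0 d |
| Monday's | 2.0 M | 0.800 equiv | one stirred flow tank at steady state, fed with the mixture as stated, mean residence time 3.0 d |  |
| Saturday's | 2.0 M | 0.800 equiv | one stirred flow tank at steady state, fed with the mixture as stated, mean residence time 30.0 d |  |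

- alder (time / d: J / %, Z / %): 0.500: 14.8, 86.7; 1.04: 23.1, 78.0; 1.67: 27.2, 70.5; 2.08: 31.3, 66.1; 2.50: 34.0, 62.8; 3.00: 39.7, 61.8

(readings scatter by 1 percentage point)

- the stated concentrations are those of everything mixed, before any reaction; amounts are the same in each set-up
- the earlier runs were made in a closed, stirred flask

- the set-up with the highest amount of J at the outlet or at the end, in percent of the Z put in ("none" if the first two lie within 2 percentage points) (Tuesday's / Wednesday's / Monday's / Saturday's / none)
- amount of J at the outlet or at the end, in percent of the Z put in, Tuesday's
- amount of J at the outlet or at the end, in percent of the Z put in, Wednesday's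
- amount of J at the outlet or at the end, in percent of the Z put in, Monday's
- amount of J at the outlet or at the end, in percent of the Z put in, Saturday's

I counted turnovers. The lifetime of Z is the time in which Z would fall by a factor e at its present pace. In a stirred tank at steady state, with J and Z summing to the charge, J over Z equals residence time over that lifetime. The sum looked sound: 102% at the last alder reading.

The first reading gave a lifetime of 3.50 d. Saturday's 30.0 d then meant 8.56 turnovers and 89.5% J. But that is more than E, the limiting reagent at 0.800 equiv, can make.

So I read the pace from 1.04 d to 3.00 d. This gave 8.42 d, the later lifetime of Z, which is longer than the first. Saturday's tank now came to 3.56 turnovers and 78.1% J. I doubted this too. By subtraction from the charge it left 1.90% of E, in percent of the Z charged, against 49.9% on the mean of those two readings.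

I therefore stretched the lifetime in inverse proportion to the E left. That gave 7.14 turnovers per unit of E left, and 59.5% J for Saturday's tank. Monday's tank had 0.356 turnovers, so I reckoned 26.3% J. By the same subtraction that left 53.7% of E beside the 49.9%, so I did not stretch the lifetime for Monday's tank. The closed flask and the tube follow the alder curve, so I read them at its last point, 39.7%.

The forecast said 38.5% for Tuesday's, 38.5% for Wednesday's, 29.5% for Monday's and 53% for Saturday's, with Saturday's as best. Its doubt was that “equilibrium would cap it near 45%”. My Saturday's figure stood above its figure, and my Monday's figure below its figure.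

Saturday's tank gave 61.1% J, the highest of the set-ups, against 39.0% for Tuesday's and 39.0% for Wednesday's. Z + E → J + Q (k = 1.90 × 10⁻⁴ M⁻¹ min⁻¹); E ⇌ D (K = 1.00, k = 9.70 × 10⁻⁴ min⁻¹)

In Saturday's tank [Z] stood at 0.778 M and [E] at 0.191 M. Its J over Z was 1.57 turnovers, so the lifetime of Z there was 19.1 d, longer than 8.42 d. Monday's tank gave 30.9% J beside 69.1% Z, a lifetime of 6.72 d, shorter than 8.42 d.

All runs are simulated with made-up constants; the scatter is artificial.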